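**Retrosynthetic overview**

1. The target is (R)-5,7-dihydroxy-6-(1-methylpiperidin-2-yl)flavone. Its only stereocentre, piperidine C2', is benzylic, bonded to C6 of ring A and flanked by the phenolic oxygens on C5 and C7, so it can be flattened into an ortho-quinone methide carbon and rebuilt under catalyst control.
2. Ring C is cut last (O1–C2 and C4–C4a) to an ortho-iodophenol, phenylacetylene and CO. The phenol used is the oxygen para to C6 and its two ortho carbons are equivalent, so only the 6-substituted flavone can form.
3. N-CH3 comes from N-CO2Me (LiAlH4). The piperidine ring is cut at N1'–C2': aza-Michael closure of a tethered methyl carbamate onto the quinone methide from a racemic 2,6-dihydroxybenzylic alcohol, under a chiral phosphoric acid.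
4. The alcohol comes from an aryl ketone, made by lithiation of 5-benzyloxyresorcinol bis-MOM ether between the two acetal ethers and opening of N-methoxycarbonylpiperidin-2-one.
5. Ring order: ring A (phloroglucinol) and ring B (phenylacetylene) are bought; the piperidine ring closes in step 7 and pyranone ring C in step 12.

Key step: step 7

Assumption: the sense of induction of a phosphoric acid catalyst cannot be assigned beforehand; TRIP is used as the enantiomer that proves to deliver the (R)-piperidine.

**Route**

Step 1
Reactants: 1 phloroglucinol; 2 benzyl bromide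
Product: 3 5-(benzyloxy)benzene-1,3-diol
Conditions: 1 (3 equiv), BnBr (1 equiv), K2CO3, DMF, 0 °C → rt
Reagents that add atoms: none
Why: Williamson O-alkylation of a phenoxide, where a threefold excess of the triol should hold the reaction at the mono-ether and unreacted phloroglucinol is washed out with water.

Step 2
Reactants: 3 5-(benzyloxy)benzene-1,3-diol
Product: 4 1-(benzyloxy)-3,5-bis(methoxymethoxy)benzene
Conditions: MOMCl, i-Pr2NEt, CH2Cl2, 0 °C → rt
Reagents that add atoms: chloromethyl methyl ether, COCCl
Why: Standard methoxymethyl acetal protection of both phenols under amine base, which also installs the two directing groups for the metalation.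

Step 3
Reactants: 5 piperidin-2-one; 6 methyl chloroformate
Product: 8 methyl 2-oxopiperidine-1-carboxylate, via lithium lactamate 7 (not isolated)
Conditions: n-BuLi, THF, −78 °C; then ClCO2Me, −78 → 0 °C
Reagents that add atoms: none
Why: N-acylation of the lithium lactamate by a chloroformate should give the imide-type N-alkoxycarbonyl lactam, whose ring carbonyl is activated toward organometallic opening.

Step 4
Reactants: 4 1-(benzyloxy)-3,5-bis(methoxymethoxy)benzene; 8 methyl 2-oxopiperidine-1-carboxylate
Product: 11 methyl N-{5-[4-(benzyloxy)-2,6-bis(methoxymethoxy)phenyl]-5-oxopentyl}carbamate, via aryllithium 9 (not isolated), via lithium hemiaminal alkoxide 10 (not isolated)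
Conditions: n-BuLi, THF, 0 °C; then 8, −78 °C; AcOH quench, −78 °C → rt
Reagents that add atoms: none
Why: Directed ortho-metalation should occur at the CH between the two MOM ethers (most acidic, chelated by two acetal oxygens), and the aryllithium adds to the ketone-like ring carbonyl of the N-acyl lactam to give a tetrahedral alkoxide that opens to the keto carbamate on quench (organolithium ring opening of an N-alkoxycarbonyl lactam), the doubly ortho-substituted ketone resisting a second addition.

Step 5
Reactants: 11 methyl N-{5-[4-(benzyloxy)-2,6-bis(methoxymethoxy)phenyl]-5-oxopentyl}carbamate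
Product: 12 methyl N-{5-[4-(benzyloxy)-2,6-dihydroxyphenyl]-5-oxopentyl}carbamate
Conditions: 2 M HCl, MeOH–THF, 40 °C
Reagents that add atoms: none
Why: Acid-catalysed cleavage of aryl MOM acetals, to which the methyl carbamate and benzyl ether are inert, while the hydrogen-bonded, doubly ortho-substituted ketone is too deactivated to condense with the carbamate N–H.

Step 6
Reactants: 12 methyl N-{5-[4-(benzyloxy)-2,6-dihydroxyphenyl]-5-oxopentyl}carbamate
Product: 13 racemic methyl N-{5-[4-(benzyloxy)-2,6-dihydroxyphenyl]-5-hydroxypentyl}carbamate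
Conditions: NaBH4 (excess), MeOH–THF, 0 °C → rt; pH 7 phosphate buffer, 0 °C; used crude
Reagents that add atoms: none
Why: Borohydride reduction of an ortho-hydroxyaryl ketone to the racemic benzylic alcohol (no stereocontrol is wanted, since step 7 erases this centre), with low temperature and a neutral quench keeping the electron-rich 2,6-dihydroxybenzyl alcohol from ionising before the catalyst is added.

Step 7
Reactants: 13 racemic methyl N-{5-[4-(benzyloxy)-2,6-dihydroxyphenyl]-5-hydroxypentyl}carbamate
Product: 15 methyl (2R)-2-[4-(benzyloxy)-2,6-dihydroxyphenyl]piperidine-1-carboxylate, via ortho-quinone methide 14 (not isolated)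
Conditions: TRIP [3,3'-bis(2,4,6-triisopropylphenyl)-1,1'-binaphthyl-2,2'-diyl hydrogen phosphate] (10 mol%, whichever enantiomer leads to the (2R) product), 4 Å MS, CH2Cl2 (0.02 M), −20 → 0 °C
Reagents that add atoms: none
Why: The phosphoric acid activates the benzylic hydroxyl of 13 through a hydrogen-bond relay with an ortho phenol and water leaves to give the planar ortho-quinone methide 14 (or its phosphate contact ion pair), so both enantiomers of 13 funnel into one achiral intermediate; the two flanking phenols make the two possible quinone methides identical and let the methide geometry equilibrate by a simple proton shift. The closest known reaction type is the chiral phosphoric acid catalysed aza-Michael addition of N–H nucleophiles to ortho-quinone methides generated in situ from ortho-hydroxybenzyl alcohols, here run intramolecularly. The piperidine ring closes by 6-exo-trig attack of the carbamate nitrogen on the exocyclic methide carbon, forming N1'–C2' and restoring the aromaticity of ring A. The C2' configuration is set by the catalyst: the phosphate holds the quinone methide oxygen through P–OH and the carbamate N–H through P=O, and the 2,4,6-triisopropylphenyl walls leave one enantioface of the methide open to the tethered nitrogen. The step needs catalysed N-closure to outrun intermolecular C-alkylation by another electron-rich ring, uncatalysed closure and re-ionisation of 15; the six-membered tether, high dilution, low temperature, molecular sieves and the weak nucleophilicity of the methyl carbamate (which reacts only when hydrogen-bonded to the phosphate) should secure this.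

Step 8
Reactants: 15 methyl (2R)-2-[4-(benzyloxy)-2,6-dihydroxyphenyl]piperidine-1-carboxylate
Product: 16 methyl (2R)-2-[4-(benzyloxy)-2,6-bis(methoxymethoxy)phenyl]piperidine-1-carboxylate
Conditions: MOMCl, i-Pr2NEt, CH2Cl2, 0 °C → rt
Reagents that add atoms: chloromethyl methyl ether, COCCl
Why: Methoxymethylation of both phenols removes the free ortho hydroxyls, so C2' can no longer ionise through a quinone methide and its configuration is locked for the following steps.

Step 9
Reactants: 16 methyl (2R)-2-[4-(benzyloxy)-2,6-bis(methoxymethoxy)phenyl]piperidine-1-carboxylate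
Product: 17 (2R)-2-[4-(benzyloxy)-2,6-bis(methoxymethoxy)phenyl]-1-methylpiperidine
Conditions: LiAlH4, THF, reflux; aqueous NaOH work-up
Reagents that add atoms: none
Why: LiAlH4 reduction of an N-methoxycarbonyl group through the hemiaminal and iminium ion turns the carbamate carbon into the N-CH3 carbon, with acetal and benzyl ethers inert to hydride and C2' untouched.

Step 10
Reactants: 17 (2R)-2-[4-(benzyloxy)-2,6-bis(methoxymethoxy)phenyl]-1-methylpiperidine
Product: 18 3,5-bis(methoxymethoxy)-4-[(2R)-1-methylpiperidin-2-yl]phenol
Conditions: H2 (1 atm), palladium on carbon (10% Pd/C), EtOAc–EtOH, rt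
Reagents that add atoms: none
Why: Catalytic hydrogenolysis of the aryl benzyl ether should be much faster than cleavage of the hindered ring benzylic C–N bond, so only the oxygen para to the piperidine-bearing carbon is set free.

Step 11
Reactants: 18 3,5-bis(methoxymethoxy)-4-[(2R)-1-methylpiperidin-2-yl]phenol
Product: 19 2-iodo-3,5-bis(methoxymethoxy)-4-[(2R)-1-methylpiperidin-2-yl]phenol
Conditions: I2 (1.0 equiv), NaHCO3, THF–H2O, 0 °C
Reagents that add atoms: iodine, [I][I]
Why: Electrophilic iodination of the phenoxide, where the only open ring positions are the two equivalent carbons ortho to the free hydroxyl, so one equivalent of iodine should give a single mono-iodide.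

Step 12
Reactants: 19 2-iodo-3,5-bis(methoxymethoxy)-4-[(2R)-1-methylpiperidin-2-yl]phenol; 20 phenylacetylene
Product: 22 5,7-bis(methoxymethoxy)-6-[(2R)-1-methylpiperidin-2-yl]-2-phenyl-4H-chromen-4-one, via ortho-hydroxyaryl ynone 21 (not isolated)
Conditions: PdCl2(PPh3)2 (5 mol%), CO (1 atm), Et2NH, DMF, 50 °C
Reagents that add atoms: carbon monoxide, [C-]#[O+]
Why: Carbonylative Sonogashira-type coupling (oxidative addition of zerovalent palladium into C–I, CO insertion, alkynylation) gives ynone 21, and diethylamine conjugate addition–elimination closes the pyranone in the 6-endo sense; because the free phenol is the oxygen para to C6, ring C can only form with O1 on that oxygen.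

Step 13
Reactants: 22 5,7-bis(methoxymethoxy)-6-[(2R)-1-methylpiperidin-2-yl]-2-phenyl-4H-chromen-4-one
Product: 23 5,7-dihydroxy-6-[(2R)-1-methylpiperidin-2-yl]-2-phenyl-4H-chromen-4-one
Conditions: 3 M HCl, MeOH, 40 °C; then aq NaHCO3 to pH 8
Reagents that add atoms: none
Why: Acid-catalysed cleavage of the two aryl MOM acetals, where the electron-poor chromone ring A and the mild temperature disfavour ionisation at C2', and basification gives the free base.

**Compound list**

1 | phloroglucinol (benzene-1,3,5-triol) | Oc1cc(O)cc(O)c1 | starting material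
2 | benzyl bromide | BrCc1ccccc1 | starting material
3 | 5-(benzyloxy)benzene-1,3-diol | Oc1cc(O)cc(OCc2ccccc2)c1 | intermediate
4 | 1-(benzyloxy)-3,5-bis(methoxymethoxy)benzene | COCOc1cc(OCOC)cc(OCc2ccccc2)c1 | intermediate
5 | piperidin-2-one | O=C1CCCCN1 | starting material
6 | methyl chloroformate | COC(=O)Cl | starting material
7 | lithium 2-oxopiperidin-1-ide | [Li]N1CCCCC1=O | intermediate (not isolated)
8 | methyl 2-oxopiperidine-1-carboxylate | COC(=O)N1CCCCC1=O | intermediate
9 | [4-(benzyloxy)-2,6-bis(methoxymethoxy)phenyl]lithium | [Li]c1c(OCOC)cc(OCc2ccccc2)cc1OCOC | intermediate (not isolated)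
10 | lithium alkoxide of racemic methyl 2-[4-(benzyloxy)-2,6-bis(methoxymethoxy)phenyl]-2-hydroxypiperidine-1-carboxylate | [Li]OC1(CCCCN1C(=O)OC)c1c(OCOC)cc(OCc2ccccc2)cc1OCOC | intermediate (not isolated)
11 | methyl N-{5-[4-(benzyloxy)-2,6-bis(methoxymethoxy)phenyl]-5-oxopentyl}carbamate | COC(=O)NCCCCC(=O)c1c(OCOC)cc(OCc2ccccc2)cc1OCOC | intermediate
12 | methyl N-{5-[4-(benzyloxy)-2,6-dihydroxyphenyl]-5-oxopentyl}carbamate | COC(=O)NCCCCC(=O)c1c(O)cc(OCc2ccccc2)cc1O | intermediate
13 | racemic methyl N-{5-[4-(benzyloxy)-2,6-dihydroxyphenyl]-5-hydroxypentyl}carbamate | COC(=O)NCCCCC(O)c1c(O)cc(OCc2ccccc2)cc1O | intermediate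
14 | methyl N-{5-[4-(benzyloxy)-2-hydroxy-6-oxocyclohexa-2,4-dien-1-ylidene]pentyl}carbamate (ortho-quinone methide, geometry not fixed) | COC(=O)NCCCCC=C1C(=O)C=C(OCc2ccccc2)C=C1O | intermediate (not isolated)
15 | methyl (2R)-2-[4-(benzyloxy)-2,6-dihydroxyphenyl]piperidine-1-carboxylate | COC(=O)N1CCCC[C@@H]1c1c(O)cc(OCc2ccccc2)cc1O | intermediate
16 | methyl (2R)-2-[4-(benzyloxy)-2,6-bis(methoxymethoxy)phenyl]piperidine-1-carboxylate | COC(=O)N1CCCC[C@@H]1c1c(OCOC)cc(OCc2ccccc2)cc1OCOC | intermediate
17 | (2R)-2-[4-(benzyloxy)-2,6-bis(methoxymethoxy)phenyl]-1-methylpiperidine | CN1CCCC[C@@H]1c1c(OCOC)cc(OCc2ccccc2)cc1OCOC | intermediate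
18 | 3,5-bis(methoxymethoxy)-4-[(2R)-1-methylpiperidin-2-yl]phenol | CN1CCCC[C@@H]1c1c(OCOC)cc(O)cc1OCOC | intermediate
19 | 2-iodo-3,5-bis(methoxymethoxy)-4-[(2R)-1-methylpiperidin-2-yl]phenol | CN1CCCC[C@@H]1c1c(OCOC)cc(O)c(I)c1OCOC | intermediate
20 | phenylacetylene | C#Cc1ccccc1 | starting material
21 | 1-{6-hydroxy-2,4-bis(methoxymethoxy)-3-[(2R)-1-methylpiperidin-2-yl]phenyl}-3-phenylprop-2-yn-1-one | CN1CCCC[C@@H]1c1c(OCOC)cc(O)c(C(=O)C#Cc2ccccc2)c1OCOC | intermediate (not isolated)
22 | 5,7-bis(methoxymethoxy)-6-[(2R)-1-methylpiperidin-2-yl]-2-phenyl-4H-chromen-4-one | CN1CCCC[C@@H]1c1c(OCOC)cc2oc(-c3ccccc3)cc(=O)c2c1OCOC | intermediate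
23 | 5,7-dihydroxy-6-[(2R)-1-methylpiperidin-2-yl]-2-phenyl-4H-chromen-4-one | CN1CCCC[C@@H]1c1c(O)cc2oc(-c3ccccc3)cc(=O)c2c1O | target

**Step count**

Total: 13 steps. Longest linear sequence: 12 steps (1 → 23 through steps 1, 2 and 4–13); step 3 is a one-step branch.

**Steps most likely to fail**

Step 7. Enantiofacial control may be eroded by uncatalysed closure and by acid re-ionisation of the product, or intermolecular C-alkylation of the electron-rich ring may outpace N-closure. The fallback gives up catalyst control and resolves instead. It sets out from 13, which is closed with an achiral acid (diphenyl phosphate, CH2Cl2) to racemic methyl 2-[4-(benzyloxy)-2,6-dihydroxyphenyl]piperidine-1-carboxylate F1. This is protected as in step 8 to the racemic bis-MOM carbamate F2 and reduced as in step 9 to racemic 2-[4-(benzyloxy)-2,6-bis(methoxymethoxy)phenyl]-1-methylpiperidine F3. The basic amine is then resolved by crystallising the salt of the (R)-amine with O,O'-di-p-toluoyltartaric acid F4 (using whichever enantiomer of the acid gives the crystalline (R)-amine salt). Treatment with aqueous Na2CO3 releases the free base, and the route is rejoined at 17.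

Step 12. Direct, non-carbonylative alkynylation and 5-exo closure to the aurone may compete with CO insertion and 6-endo closure, or oxidative addition into the hindered, electron-rich C–I bond may be sluggish. The fallback avoids palladium and the iodide. It sets out from 18, which is ortho-formylated (MgCl2, Et3N, paraformaldehyde, MeCN, reflux) to 6-hydroxy-2,4-bis(methoxymethoxy)-3-[(2R)-1-methylpiperidin-2-yl]benzaldehyde F5. Excess lithium phenylacetylide (from 20 and n-BuLi, THF, −78 °C) should give 2-(1-hydroxy-3-phenylprop-2-yn-1-yl)-3,5-bis(methoxymethoxy)-4-[(2R)-1-methylpiperidin-2-yl]phenol F6 as a mixture of carbinol epimers. MnO2 in CH2Cl2 oxidises the propargylic alcohol to ynone 21, and the route is rejoined there; Et2NH then closes 21 to 22 as in step 12.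

Step 4. Metalation may occur next to the benzyl ether or at the benzylic CH2 (followed by Wittig rearrangement), or the hindered aryllithium may deprotonate the lactam or attack the carbamate carbonyl instead of the ring carbonyl. The fallback avoids lithiation and the MOM ethers altogether. It sets out from 1: commercial 5-aminopentanoic acid is N-acylated with 6 (aq NaOH, 0 °C) to 5-[(methoxycarbonyl)amino]pentanoic acid F7. Friedel–Crafts acylation of 1 with F7 in BF3·OEt2 at 80 °C should give methyl N-[5-oxo-5-(2,4,6-trihydroxyphenyl)pentyl]carbamate F8. The non-chelated, most acidic 4-hydroxyl is then benzylated with 2 (1 equiv, K2CO3, acetone), and the route is rejoined at 12, bypassing steps 1, 2, 4 and 5.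

**Further compounds**

F1 | step 7 | racemic methyl 2-[4-(benzyloxy)-2,6-dihydroxyphenyl]piperidine-1-carboxylate | COC(=O)N1CCCCC1c1c(O)cc(OCc2ccccc2)cc1O
F2 | step 7 | racemic methyl 2-[4-(benzyloxy)-2,6-bis(methoxymethoxy)phenyl]piperidine-1-carboxylate | COC(=O)N1CCCCC1c1c(OCOC)cc(OCc2ccccc2)cc1OCOC
F3 | step 7 | racemic 2-[4-(benzyloxy)-2,6-bis(methoxymethoxy)phenyl]-1-methylpiperidine | CN1CCCCC1c1c(OCOC)cc(OCc2ccccc2)cc1OCOC
F4 | step 7 | 1:1 salt of (2R)-2-[4-(benzyloxy)-2,6-bis(methoxymethoxy)phenyl]-1-methylpiperidine with one enantiomer of 2,3-bis(4-methylbenzoyloxy)butanedioic acid (the SMILES omits the stereocentres of the acid) | CN1CCCC[C@@H]1c1c(OCOC)cc(OCc2ccccc2)cc1OCOC.OC(=O)C(OC(=O)c1ccc(C)cc1)C(OC(=O)c1ccc(C)cc1)C(O)=O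
F5 | step 12 | 6-hydroxy-2,4-bis(methoxymethoxy)-3-[(2R)-1-methylpiperidin-2-yl]benzaldehyde | CN1CCCC[C@@H]1c1c(OCOC)cc(O)c(C=O)c1OCOC
F6 | step 12 | 2-(1-hydroxy-3-phenylprop-2-yn-1-yl)-3,5-bis(methoxymethoxy)-4-[(2R)-1-methylpiperidin-2-yl]phenol (both carbinol epimers) | CN1CCCC[C@@H]1c1c(OCOC)cc(O)c(C(O)C#Cc2ccccc2)c1OCOC
F7 | step 4 | 5-[(methoxycarbonyl)amino]pentanoic acid | COC(=O)NCCCCC(=O)O
F8 | step 4 | methyl N-[5-oxo-5-(2,4,6-trihydroxyphenyl)pentyl]carbamate | COC(=O)NCCCCC(=O)c1c(O)cc(O)cc1O
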